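**Plan**

Numbering is that of germacrane/eudesmane: C10 carries C14, C4 carries C15, C7 carries C11 (C12 carbonyl, C13 methylene), the lactone oxygen sits on C8 and the free hydroxyl on C6.
Retrosynthesis: cut the C15 O–acyl bond (4-hydroxytiglate) and the C11=C13 methylene, then re-join C5–C10 while adding a C2=C3 bond (ten-membered ring back to a decalin). In the decalin cut O8–C12, C7–C11, the C6–O and C8–O bonds (back to olefins) and finally C4–C5 and C1–C10 (annulation).
Enabling feature: the two ring-trans olefins C1=C10 and C4=C5 flank the C2–C3 ethano unit, so the ten-membered ring is the opened form of a cyclohexa-1,3-diene C1=C2–C3=C4 whose sixth σ-bond is C5–C10, that is, of ring A of a trans-fused eudesma-1,3-diene.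
Forward: ring B is bought as 2-methylcyclohexanone, ring A is annulated onto it, the acetate arm is coupled to C7, the γ-lactone is closed on O8, ring A is taken to the diene, light opens the bicycle to the ten-membered ring, and the side-chain acid is joined last.
Stereochemistry: C10 from a chiral-amine-controlled Michael addition; C7/C8 and C5/C6 from two syn hydroborations on the face opposite the axial C10 methyl; both ring-olefin geometries from conrotation of the trans ring fusion; the tiglate (E)-geometry from a stabilised ylide.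

Key step: step 17

Remark: the silyloxypropanal, the Reformatsky reagent, the silyloxyacetaldehyde and the phosphorane are taken as catalogue compounds; α/β refer to the usual eudesmane/germacrane drawings (C10 methyl and C7 side chain β); C4 of the ring-A intermediates is drawn as the equatorial 4α-CH2OSi epimer, and either epimer converges when C3=C4 is made.

**Route**

Step 1
Reactants: 1 3-[(tert-butyldiphenylsilyl)oxy]propanal; 2 vinylmagnesium bromide
Product: 3 (±)-5-[(tert-butyldiphenylsilyl)oxy]pent-1-en-3-ol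
Conditions: THF, −78 → 0 °C; aq NH4Cl
Reagents that add atoms: none
Why: Grignard 1,2-addition to the aldehyde should give the racemic allylic alcohol, whose carbinol centre is removed in the next step.

Step 2
Reactants: 3 (±)-5-[(tert-butyldiphenylsilyl)oxy]pent-1-en-3-ol
Product: 4 5-[(tert-butyldiphenylsilyl)oxy]pent-1-en-3-one
Conditions: Dess–Martin periodinane, CH2Cl2, 20 °C
Reagents that add atoms: none
Why: Dess–Martin oxidation should give the vinyl ketone under non-basic conditions that do not eliminate the β-silyloxy group.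

Step 3
Reactants: 5 (±)-2-methylcyclohexan-1-one; 6 (R)-1-phenylethylamine; 4 5-[(tert-butyldiphenylsilyl)oxy]pent-1-en-3-one
Product: 9 (2S)-2-{5-[(tert-butyldiphenylsilyl)oxy]-3-oxopentyl}-2-methylcyclohexan-1-one, via ketimine 7 (not isolated), via Michael-adduct imine 8 (not isolated)
Conditions: 5 + 6, toluene, reflux (Dean–Stark); then 4, THF, 40 °C; then 20% aq AcOH, 20 °C
Reagents that add atoms: water, O
Why: Asymmetric Michael addition of a chiral imine: the more substituted secondary-enamine tautomer of 7 adds to the enone in a compact aza-ene-like transition state on the face away from the phenyl group, so the (R)-amine should set the (S)-quaternary centre C10 (mirror image of the known (S)-amine/methyl vinyl ketone case), and hydrolysis frees the 1,5-diketone and the auxiliary.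

Step 4
Reactants: 9 (2S)-2-{5-[(tert-butyldiphenylsilyl)oxy]-3-oxopentyl}-2-methylcyclohexan-1-one
Product: 10 (4aS)-1-{[(tert-butyldiphenylsilyl)oxy]methyl}-4a-methyl-4,4a,5,6,7,8-hexahydronaphthalen-2(3H)-one
Conditions: TsOH·H2O (10 mol %), benzene, reflux (Dean–Stark)
Reagents that add atoms: none
Why: Acid-catalysed intramolecular aldol condensation (second stage of a Robinson annulation) should close ring A (C4–C5), acid being chosen over alkoxide so that water is lost from the tertiary aldol instead of silanolate from C15 by E1cB.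

Step 5
Reactants: 10 (4aS)-1-{[(tert-butyldiphenylsilyl)oxy]methyl}-4a-methyl-4,4a,5,6,7,8-hexahydronaphthalen-2(3H)-one
Product: 11 15-[(tert-butyldiphenylsilyl)oxy]-3,3-(ethylenedioxy)-11,12,13-trinor-4βH-eudesm-5-ene
Conditions: ethylene glycol, TsOH·H2O (cat.), benzene, reflux (Dean–Stark)
Reagents that add atoms: ethylene glycol, OCCO
Why: Deconjugative ketalisation of a Δ4-3-ketone (via the dienol ether, as with steroidal enones) should protect C3 and move the olefin to C5=C6, which leaves C7 as the only allylic methylene.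

Step 6
Reactants: 11 15-[(tert-butyldiphenylsilyl)oxy]-3,3-(ethylenedioxy)-11,12,13-trinor-4βH-eudesm-5-ene
Product: 12 15-[(tert-butyldiphenylsilyl)oxy]-3,3-(ethylenedioxy)-11,12,13-trinor-4βH-eudesm-5-en-7-one
Conditions: t-BuOOH, Rh2(cap)4 (1 mol %), K2CO3, CH2Cl2, 20 °C
Reagents that add atoms: tert-butyl hydroperoxide, CC(C)(C)OO
Why: Dirhodium-catalysed allylic oxidation of a Δ5-olefin should give the Δ5-7-ketone as it does with Δ5-steroids, because C7 is the only allylic CH2 (H-4 is tertiary and flanked by the ketal).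

Step 7
Reactants: 12 15-[(tert-butyldiphenylsilyl)oxy]-3,3-(ethylenedioxy)-11,12,13-trinor-4βH-eudesm-5-en-7-one
Product: 13 15-[(tert-butyldiphenylsilyl)oxy]-3,3-(ethylenedioxy)-11,12,13-trinor-4βH-eudesma-5,7-dien-7-yl trifluoromethanesulfonate
Conditions: LiHMDS, THF, −78 °C; PhNTf2, −78 → 0 °C
Reagents that add atoms: N-phenylbis(trifluoromethanesulfonimide), O=S(=O)(N(c1ccccc1)S(=O)(=O)C(F)(F)F)C(F)(F)F
Why: Kinetic α′-deprotonation of the enone at C8 followed by O-triflation (enol triflate formation) should give the cross-conjugated dienyl triflate.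

Step 8
Reactants: 13 dienyl triflate; 14 (2-ethoxy-2-oxoethyl)zinc bromide
Product: 15 ethyl 15-[(tert-butyldiphenylsilyl)oxy]-3,3-(ethylenedioxy)-13-nor-4βH-eudesma-5,7-dien-12-oate
Conditions: Pd(PPh3)4 (5 mol %), THF, 50 °C
Reagents that add atoms: none
Why: Palladium-catalysed Negishi-type coupling of an enol triflate with a Reformatsky reagent should form C7–C11 at the position fixed by the triflate, so no ketone-enolate regiochemistry is involved.

Step 9
Reactants: 15 ethyl 15-[(tert-butyldiphenylsilyl)oxy]-3,3-(ethylenedioxy)-13-nor-4βH-eudesma-5,7-dien-12-oate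
Product: 17 ethyl 15-[(tert-butyldiphenylsilyl)oxy]-3,3-(ethylenedioxy)-8α-hydroxy-13-nor-4βH,7αH-eudesm-5-en-12-oate, via alkyl-9-BBN adduct 16 (not isolated)
Conditions: 9-BBN, THF, 0 → 50 °C; then NaBO3·4H2O, THF–H2O, 20 °C
Reagents that add atoms: sodium perborate, [Na+].[Na+].O[B-]1(O)OO[B-](O)(O)OO1
Why: Hydroboration–oxidation of the conjugated diene with 9-BBN should take place at the less hindered C7=C8 bond with boron on the CH terminus C8 and from the α-face opposite the C10 methyl (syn addition), which sets 7α-H and 8α-OH while the hindered C5=C6 bond and the ester are left untouched.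

Step 10
Reactants: 17 ethyl 8α-hydroxy ester
Product: 18 15-[(tert-butyldiphenylsilyl)oxy]-3,3-(ethylenedioxy)-13-nor-4βH,7αH,8βH-eudesm-5-en-12,8-olide
Conditions: CSA (10 mol %), toluene, 60 °C
Reagents that add atoms: none
Why: Acid-catalysed lactonisation (intramolecular transesterification) should close the trans-fused γ-lactone from the only hydroxyl present, so the 12,8-regiochemistry is unambiguous.

Step 11
Reactants: 18 Δ5 12,8-lactone
Product: 20 15-[(tert-butyldiphenylsilyl)oxy]-3,3-(ethylenedioxy)-6α-hydroxy-13-nor-4βH,5αH,7αH,8βH-eudesman-12,8-olide, via alkylborane 19 (not isolated)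
Conditions: BH3·THF, THF, 0 °C; then MeOH; 30% H2O2, pH 7 phosphate buffer, 0 → 20 °C
Reagents that add atoms: hydrogen peroxide, OO
Why: Hydroboration–oxidation of the Δ5-olefin from the α-face (anti to the axial C10 methyl, as in Δ5-steroids) should place boron on C6 and hydrogen on C5 by syn addition, giving the trans ring fusion and the equatorial 6α-alcohol, with a neutral oxidation that keeps the lactone closed.

Step 12
Reactants: 20 6α-hydroxy lactone
Product: 21 15-[(tert-butyldiphenylsilyl)oxy]-3,3-(ethylenedioxy)-6α-[(triisopropylsilyl)oxy]-13-nor-4βH,5αH,7αH,8βH-eudesman-12,8-olide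
Conditions: TIPSOTf, 2,6-lutidine, CH2Cl2, 0 → 20 °C
Reagents that add atoms: triisopropylsilyl trifluoromethanesulfonate, CC(C)[Si](OS(=O)(=O)C(F)(F)F)(C(C)C)C(C)C
Why: Silylation with a silyl triflate and a hindered base should protect the flanked equatorial C6 alcohol as a robust ether that also blocks translactonisation to O6.

Step 13
Reactants: 21 TIPS ether ketal
Product: 22 15-[(tert-butyldiphenylsilyl)oxy]-3-oxo-6α-[(triisopropylsilyl)oxy]-13-nor-4βH,5αH,7αH,8βH-eudesman-12,8-olide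
Conditions: 1 M aq HCl, THF, 20 °C
Reagents that add atoms: water, O
Why: Acid hydrolysis of the dioxolane (acetal hydrolysis) should free the C3 ketone while both silyl ethers and the lactone survive, and C4 equilibrates to the equatorial epimer.

Step 14
Reactants: 22 3-ketone
Product: 24 15-[(tert-butyldiphenylsilyl)oxy]-3-oxo-6α-[(triisopropylsilyl)oxy]-13-nor-4βH,5αH,7αH,8βH-eudesm-1-en-12,8-olide, via silyl enol ether 23 (not isolated)
Conditions: TMSOTf, Et3N, CH2Cl2, 0 °C; then Pd(OAc)2, MeCN, 20 °C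
Reagents that add atoms: none
Why: Saegusa–Ito oxidation: soft enolisation should silylate the ketone towards the unsubstituted C2 without touching the lactone, and Pd(II) dehydrosilylation then gives the Δ1-3-ketone.

Step 15
Reactants: 24 Δ1-3-ketone
Product: 25 15-[(tert-butyldiphenylsilyl)oxy]-6α-[(triisopropylsilyl)oxy]-3-{[(trifluoromethyl)sulfonyl]oxy}-13-nor-5αH,7αH,8βH-eudesma-1,3-dien-12,8-olide
Conditions: Tf2O, 2,6-di-tert-butyl-4-methylpyridine, CH2Cl2, 0 → 20 °C
Reagents that add atoms: trifluoromethanesulfonic anhydride, O=S(=O)(OS(=O)(=O)C(F)(F)F)C(F)(F)F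
Why: Enol triflate formation by O-triflation of the enone and loss of its only α′-proton (H-4; C10 is quaternary) should give the 1,3-dien-3-yl triflate chemoselectively, since the lactone is not activated under these non-basic conditions.

Step 16
Reactants: 25 dienyl triflate
Product: 26 15-[(tert-butyldiphenylsilyl)oxy]-6α-[(triisopropylsilyl)oxy]-13-nor-5αH,7αH,8βH-eudesma-1,3-dien-12,8-olide
Conditions: Pd(OAc)2 (5 mol %), PPh3, HCO2H, n-Bu3N, DMF, 60 °C
Reagents that add atoms: none
Why: Palladium-catalysed formate reduction of the enol triflate should replace OTf by H and deliver the homoannular 1,3-diene with the trans ring fusion intact.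

Step 17
Reactants: 26 15-[(tert-butyldiphenylsilyl)oxy]-6α-[(triisopropylsilyl)oxy]-13-nor-5αH,7αH,8βH-eudesma-1,3-dien-12,8-olide
Product: 27 15-[(tert-butyldiphenylsilyl)oxy]-6α-[(triisopropylsilyl)oxy]-13-nor-7αH,8βH-germacra-1(10)E,2Z,4Z-trien-12,8-olide (ring-trans at C1=C10 and C4=C5)
Conditions: hν (254 nm, quartz), degassed MeOH–THF, −30 °C; solution kept cold and used at once
Reagents that add atoms: none
Why: Direct excitation of the ring-A cyclohexa-1,3-diene (C1=C2–C3=C4) should induce a conrotatory 6π electrocyclic ring opening in which the C5–C10 σ-bond is cleaved and C1=C10 and C4=C5 are formed. The closest known reaction type is the photochemical opening of trans-fused eudesma-1,3-dien-olides, and of provitamin-D-type dienes, to cyclodeca-1(10),2,4-trienes. The ten-membered ring is therefore not closed by a cyclisation but arises by scission of the bond shared by the two six-membered rings, the lactone ring staying intact. No new stereocentre is created and C6, C7 and C8 are spectators; the new olefin geometries follow from conrotation of the trans ring fusion (H-5 α, C10 methyl β), which turns C6 and C9 outwards and gives ring-trans C1=C10 and C4=C5 around a cis C2=C3. The step needs absorption by the diene alone and survival of a triene that recloses thermally and photochemically: the lactone is kept saturated at C11, the silyl phenyl groups absorb far more weakly than the diene, and the cold solution is taken straight into the reduction.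

Step 18
Reactants: 27 germacra-1(10),2,4-triene lactone
Product: 28 15-[(tert-butyldiphenylsilyl)oxy]-6α-[(triisopropylsilyl)oxy]-13-nor-7αH,8βH-germacra-1(10)E,4Z-dien-12,8-olide
Conditions: KO2CN=NCO2K, AcOH, MeOH–THF, −30 → −10 °C
Reagents that add atoms: none
Why: Diimide reduction (concerted syn transfer of H2) should saturate the cis-disubstituted C2=C3 bond far faster than the two trisubstituted olefins or the lactone, which removes the 6π system and makes the ring opening irreversible.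

Step 19
Reactants: 28 germacra-1(10),4-diene lactone
Product: 31 15-[(tert-butyldiphenylsilyl)oxy]-6α-[(triisopropylsilyl)oxy]-7αH,8βH-germacra-1(10)E,4Z,11(13)-trien-12,8-olide, via Mannich base 29 (not isolated), via methiodide 30 (not isolated)
Conditions: LDA, THF, −78 °C; CH2=NMe2+ I−, −78 → 0 °C; then MeI, MeOH, 20 °C; then aq NaHCO3, EtOAc, 20 °C
Reagents that add atoms: Eschenmoser's salt (N,N-dimethylmethyleneiminium iodide), C=[N+](C)C.[I-]
Why: α-Methylenation by Mannich reaction of the lactone lithium enolate with Eschenmoser's salt, N-methylation and base-induced elimination of trimethylamine should install C13, the C11 configuration of the intermediates being irrelevant.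

Step 20
Reactants: 31 α-methylene lactone
Product: 32 15-hydroxy-6α-[(triisopropylsilyl)oxy]-7αH,8βH-germacra-1(10)E,4Z,11(13)-trien-12,8-olide
Conditions: TBAF, AcOH, THF, 0 → 20 °C
Reagents that add atoms: none
Why: Acetic-acid-buffered fluoride desilylation should cleave the primary allylic TBDPS ether much faster than the hindered secondary TIPS ether and without adding to the methylene lactone.

Step 21
Reactants: 33 [(tert-butyldimethylsilyl)oxy]acetaldehyde; 34 ethyl 2-(triphenyl-λ5-phosphanylidene)propanoate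
Product: 35 ethyl (2E)-4-[(tert-butyldimethylsilyl)oxy]-2-methylbut-2-enoate
Conditions: CH2Cl2, 20 °C
Reagents that add atoms: none
Why: Wittig olefination with the stabilised α-branched ylide should give the trisubstituted (E)-enoate.

Step 22
Reactants: 35 ethyl (2E)-4-[(tert-butyldimethylsilyl)oxy]-2-methylbut-2-enoate
Product: 36 (2E)-4-[(tert-butyldimethylsilyl)oxy]-2-methylbut-2-enoic acid
Conditions: LiOH, THF–H2O, 20 °C; then 1 M HCl to pH 4
Reagents that add atoms: lithium hydroxide, [Li+].[OH-]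
Why: Ester saponification should give the acid while the primary TBS ether and the olefin geometry are retained.

Step 23
Reactants: 32 C15 alcohol; 36 (2E)-4-[(tert-butyldimethylsilyl)oxy]-2-methylbut-2-enoic acid
Product: 37 15-({(2E)-4-[(tert-butyldimethylsilyl)oxy]-2-methylbut-2-enoyl}oxy)-6α-[(triisopropylsilyl)oxy]-7αH,8βH-germacra-1(10)E,4Z,11(13)-trien-12,8-olide
Conditions: EDC·HCl, DMAP, CH2Cl2, 0 → 20 °C
Reagents that add atoms: none
Why: Carbodiimide (Steglich) esterification should acylate the primary allylic C15 alcohol, the only free hydroxyl.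

Step 24
Reactants: 37 bis-silyl ether
Product: 38 6α-hydroxy-15-{[(2E)-4-hydroxy-2-methylbut-2-enoyl]oxy}-7αH,8βH-germacra-1(10)E,4Z,11(13)-trien-12,8-olide
Conditions: HF·pyridine, pyridine, THF, 0 → 20 °C
Reagents that add atoms: none
Why: Global desilylation with buffered HF·pyridine should remove the primary TBS and the secondary TIPS ether under non-basic conditions, which avoids translactonisation to O6, conjugate addition to the methylene lactone and ester cleavage.

**Compound list**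

1 | 3-[(tert-butyldiphenylsilyl)oxy]propanal | O=CCCO[Si](c1ccccc1)(c2ccccc2)C(C)(C)C | starting material
2 | vinylmagnesium bromide | C=C[Mg]Br | starting material
3 | (±)-5-[(tert-butyldiphenylsilyl)oxy]pent-1-en-3-ol | C=CC(O)CCO[Si](c1ccccc1)(c2ccccc2)C(C)(C)C | intermediate
4 | 5-[(tert-butyldiphenylsilyl)oxy]pent-1-en-3-one | C=CC(=O)CCO[Si](c1ccccc1)(c2ccccc2)C(C)(C)C | intermediate
5 | (±)-2-methylcyclohexan-1-one | CC1CCCCC1=O | starting material
6 | (R)-1-phenylethylamine | C[C@@H](N)c1ccccc1 | starting material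
7 | 2-methyl-N-[(1R)-1-phenylethyl]cyclohexan-1-imine (both ring C2 epimers) | CC1CCCCC1=N[C@H](C)c2ccccc2 | intermediate
8 | (2S)-2-{5-[(tert-butyldiphenylsilyl)oxy]-3-oxopentyl}-2-methyl-N-[(1R)-1-phenylethyl]cyclohexan-1-imine | C[C@@]1(CCC(=O)CCO[Si](c2ccccc2)(c3ccccc3)C(C)(C)C)CCCCC1=N[C@H](C)c4ccccc4 | intermediate
9 | (2S)-2-{5-[(tert-butyldiphenylsilyl)oxy]-3-oxopentyl}-2-methylcyclohexan-1-one | C[C@@]1(CCC(=O)CCO[Si](c2ccccc2)(c3ccccc3)C(C)(C)C)CCCCC1=O | intermediate
10 | (4aS)-1-{[(tert-butyldiphenylsilyl)oxy]methyl}-4a-methyl-4,4a,5,6,7,8-hexahydronaphthalen-2(3H)-one (15-silyloxy-11,12,13-trinoreudesm-4-en-3-one) | C[C@]12CCC(=O)C(CO[Si](c3ccccc3)(c4ccccc4)C(C)(C)C)=C1CCCC2 | intermediate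
11 | 15-[(tert-butyldiphenylsilyl)oxy]-3,3-(ethylenedioxy)-11,12,13-trinor-4βH-eudesm-5-ene (10β-methyl) | C[C@]12CCC3(OCCO3)[C@@H](CO[Si](c4ccccc4)(c5ccccc5)C(C)(C)C)C1=CCCC2 | intermediate
12 | 15-[(tert-butyldiphenylsilyl)oxy]-3,3-(ethylenedioxy)-11,12,13-trinor-4βH-eudesm-5-en-7-one | C[C@]12CCC3(OCCO3)[C@@H](CO[Si](c4ccccc4)(c5ccccc5)C(C)(C)C)C1=CC(=O)CC2 | intermediate
13 | 15-[(tert-butyldiphenylsilyl)oxy]-3,3-(ethylenedioxy)-11,12,13-trinor-4βH-eudesma-5,7-dien-7-yl trifluoromethanesulfonate | C[C@]12CCC3(OCCO3)[C@@H](CO[Si](c4ccccc4)(c5ccccc5)C(C)(C)C)C1=CC(OS(=O)(=O)C(F)(F)F)=CC2 | intermediate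
14 | (2-ethoxy-2-oxoethyl)zinc bromide | CCOC(=O)C[Zn]Br | starting material
15 | ethyl 15-[(tert-butyldiphenylsilyl)oxy]-3,3-(ethylenedioxy)-13-nor-4βH-eudesma-5,7-dien-12-oate | C[C@]12CCC3(OCCO3)[C@@H](CO[Si](c4ccccc4)(c5ccccc5)C(C)(C)C)C1=CC(CC(=O)OCC)=CC2 | intermediate
16 | ethyl 8α-(9-borabicyclo[3.3.1]nonan-9-yl)-15-[(tert-butyldiphenylsilyl)oxy]-3,3-(ethylenedioxy)-13-nor-4βH,7αH-eudesm-5-en-12-oate | C[C@]12CCC3(OCCO3)[C@@H](CO[Si](c4ccccc4)(c5ccccc5)C(C)(C)C)C1=C[C@H](CC(=O)OCC)[C@@H](B6C7CCCC6CCC7)C2 | intermediate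
17 | ethyl 15-[(tert-butyldiphenylsilyl)oxy]-3,3-(ethylenedioxy)-8α-hydroxy-13-nor-4βH,7αH-eudesm-5-en-12-oate | C[C@]12CCC3(OCCO3)[C@@H](CO[Si](c4ccccc4)(c5ccccc5)C(C)(C)C)C1=C[C@H](CC(=O)OCC)[C@@H](O)C2 | intermediate
18 | 15-[(tert-butyldiphenylsilyl)oxy]-3,3-(ethylenedioxy)-13-nor-4βH,7αH,8βH-eudesm-5-en-12,8-olide | C[C@]12CCC3(OCCO3)[C@@H](CO[Si](c4ccccc4)(c5ccccc5)C(C)(C)C)C1=C[C@@H]6CC(=O)O[C@H]6C2 | intermediate
19 | 6α-boranyl-15-[(tert-butyldiphenylsilyl)oxy]-3,3-(ethylenedioxy)-13-nor-4βH,5αH,7αH,8βH-eudesman-12,8-olide | C[C@]12CCC3(OCCO3)[C@@H](CO[Si](c4ccccc4)(c5ccccc5)C(C)(C)C)[C@@H]1[C@@H](B)[C@@H]6CC(=O)O[C@H]6C2 | intermediate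
20 | 15-[(tert-butyldiphenylsilyl)oxy]-3,3-(ethylenedioxy)-6α-hydroxy-13-nor-4βH,5αH,7αH,8βH-eudesman-12,8-olide | C[C@]12CCC3(OCCO3)[C@@H](CO[Si](c4ccccc4)(c5ccccc5)C(C)(C)C)[C@@H]1[C@@H](O)[C@@H]6CC(=O)O[C@H]6C2 | intermediate
21 | 15-[(tert-butyldiphenylsilyl)oxy]-3,3-(ethylenedioxy)-6α-[(triisopropylsilyl)oxy]-13-nor-4βH,5αH,7αH,8βH-eudesman-12,8-olide | C[C@]12CCC3(OCCO3)[C@@H](CO[Si](c4ccccc4)(c5ccccc5)C(C)(C)C)[C@@H]1[C@@H](O[Si](C(C)C)(C(C)C)C(C)C)[C@@H]6CC(=O)O[C@H]6C2 | intermediate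
22 | 15-[(tert-butyldiphenylsilyl)oxy]-3-oxo-6α-[(triisopropylsilyl)oxy]-13-nor-4βH,5αH,7αH,8βH-eudesman-12,8-olide | C[C@]12CCC(=O)[C@@H](CO[Si](c4ccccc4)(c5ccccc5)C(C)(C)C)[C@@H]1[C@@H](O[Si](C(C)C)(C(C)C)C(C)C)[C@@H]6CC(=O)O[C@H]6C2 | intermediate
23 | 15-[(tert-butyldiphenylsilyl)oxy]-6α-[(triisopropylsilyl)oxy]-3-[(trimethylsilyl)oxy]-13-nor-4βH,5αH,7αH,8βH-eudesm-2-en-12,8-olide | C[C@]12CC=C(O[Si](C)(C)C)[C@@H](CO[Si](c4ccccc4)(c5ccccc5)C(C)(C)C)[C@@H]1[C@@H](O[Si](C(C)C)(C(C)C)C(C)C)[C@@H]6CC(=O)O[C@H]6C2 | intermediate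
24 | 15-[(tert-butyldiphenylsilyl)oxy]-3-oxo-6α-[(triisopropylsilyl)oxy]-13-nor-4βH,5αH,7αH,8βH-eudesm-1-en-12,8-olide | C[C@]12C=CC(=O)[C@@H](CO[Si](c4ccccc4)(c5ccccc5)C(C)(C)C)[C@@H]1[C@@H](O[Si](C(C)C)(C(C)C)C(C)C)[C@@H]6CC(=O)O[C@H]6C2 | intermediate
25 | 15-[(tert-butyldiphenylsilyl)oxy]-6α-[(triisopropylsilyl)oxy]-3-{[(trifluoromethyl)sulfonyl]oxy}-13-nor-5αH,7αH,8βH-eudesma-1,3-dien-12,8-olide | C[C@]12C=CC(OS(=O)(=O)C(F)(F)F)=C(CO[Si](c4ccccc4)(c5ccccc5)C(C)(C)C)[C@@H]1[C@@H](O[Si](C(C)C)(C(C)C)C(C)C)[C@@H]6CC(=O)O[C@H]6C2 | intermediate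
26 | 15-[(tert-butyldiphenylsilyl)oxy]-6α-[(triisopropylsilyl)oxy]-13-nor-5αH,7αH,8βH-eudesma-1,3-dien-12,8-olide (10β-methyl, trans-fused) | C[C@]12C=CC=C(CO[Si](c4ccccc4)(c5ccccc5)C(C)(C)C)[C@@H]1[C@@H](O[Si](C(C)C)(C(C)C)C(C)C)[C@@H]6CC(=O)O[C@H]6C2 | intermediate
27 | 15-[(tert-butyldiphenylsilyl)oxy]-6α-[(triisopropylsilyl)oxy]-13-nor-7αH,8βH-germacra-1(10)E,2Z,4Z-trien-12,8-olide | O=C1C[C@@H]2[C@@H](O1)C/C(C)=C/C=C\C(CO[Si](c3ccccc3)(c4ccccc4)C(C)(C)C)=C\[C@H]2O[Si](C(C)C)(C(C)C)C(C)C | intermediate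
28 | 15-[(tert-butyldiphenylsilyl)oxy]-6α-[(triisopropylsilyl)oxy]-13-nor-7αH,8βH-germacra-1(10)E,4Z-dien-12,8-olide | O=C1C[C@@H]2[C@@H](O1)C/C(C)=C/CC/C(CO[Si](c3ccccc3)(c4ccccc4)C(C)(C)C)=C/[C@H]2O[Si](C(C)C)(C(C)C)C(C)C | intermediate
29 | 15-[(tert-butyldiphenylsilyl)oxy]-13-(dimethylamino)-6α-[(triisopropylsilyl)oxy]-7αH,8βH,11αH-germacra-1(10)E,4Z-dien-12,8-olide | CN(C)C[C@@H]1C(=O)O[C@H]2C/C(C)=C/CC/C(CO[Si](c3ccccc3)(c4ccccc4)C(C)(C)C)=C/[C@@H](O[Si](C(C)C)(C(C)C)C(C)C)[C@H]12 | intermediate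
30 | 13-(trimethylammonio) analogue of 29, iodide | C[N+](C)(C)C[C@@H]1C(=O)O[C@H]2C/C(C)=C/CC/C(CO[Si](c3ccccc3)(c4ccccc4)C(C)(C)C)=C/[C@@H](O[Si](C(C)C)(C(C)C)C(C)C)[C@H]12.[I-] | intermediate
31 | 15-[(tert-butyldiphenylsilyl)oxy]-6α-[(triisopropylsilyl)oxy]-7αH,8βH-germacra-1(10)E,4Z,11(13)-trien-12,8-olide | C=C1C(=O)O[C@H]2C/C(C)=C/CC/C(CO[Si](c3ccccc3)(c4ccccc4)C(C)(C)C)=C/[C@@H](O[Si](C(C)C)(C(C)C)C(C)C)[C@H]12 | intermediate
32 | 15-hydroxy-6α-[(triisopropylsilyl)oxy]-7αH,8βH-germacra-1(10)E,4Z,11(13)-trien-12,8-olide | C=C1C(=O)O[C@H]2C/C(C)=C/CC/C(CO)=C/[C@@H](O[Si](C(C)C)(C(C)C)C(C)C)[C@H]12 | intermediate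
33 | [(tert-butyldimethylsilyl)oxy]acetaldehyde | O=CCO[Si](C)(C)C(C)(C)C | starting material
34 | ethyl 2-(triphenyl-λ5-phosphanylidene)propanoate | CCOC(=O)C(C)=P(c1ccccc1)(c2ccccc2)c3ccccc3 | starting material
35 | ethyl (2E)-4-[(tert-butyldimethylsilyl)oxy]-2-methylbut-2-enoate | CCOC(=O)/C(C)=C/CO[Si](C)(C)C(C)(C)C | intermediate
36 | (2E)-4-[(tert-butyldimethylsilyl)oxy]-2-methylbut-2-enoic acid | OC(=O)/C(C)=C/CO[Si](C)(C)C(C)(C)C | intermediate
37 | 15-({(2E)-4-[(tert-butyldimethylsilyl)oxy]-2-methylbut-2-enoyl}oxy)-6α-[(triisopropylsilyl)oxy]-7αH,8βH-germacra-1(10)E,4Z,11(13)-trien-12,8-olide | C=C1C(=O)O[C@H]2C/C(C)=C/CC/C(COC(=O)/C(C)=C/CO[Si](C)(C)C(C)(C)C)=C/[C@@H](O[Si](C(C)C)(C(C)C)C(C)C)[C@H]12 | intermediate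
38 | 6α-hydroxy-15-{[(2E)-4-hydroxy-2-methylbut-2-enoyl]oxy}-7αH,8βH-germacra-1(10)E,4Z,11(13)-trien-12,8-olide | C=C1C(=O)O[C@H]2C/C(C)=C/CC/C(COC(=O)/C(C)=C/CO)=C/[C@@H](O)[C@H]12 | target

**Count and risks**

Total steps: 24. Longest linear sequence: 22 (steps 1–20, 23, 24).

Most likely to fail:

1. Step 17. The triene can be drained before it is reduced: it recloses photochemically to 26 and thermally to the cis-fused diene, and it can isomerise further under continued irradiation. Fallback: the triene is trapped as it forms instead of being accumulated and reduced afterwards. The cold methanolic solution of 26 is circulated in a closed loop between the irradiation cell and a cooled bed of W-2 Raney nickel under hydrogen, so that the cis C2=C3 bond is hydrogenated heterogeneously as soon as it appears. This replaces the separate diimide step, sets out from 26 and comes back at 28; no new compound is made (F0).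

2. Step 9. Site selectivity in the hydroboration of the diene may be lost (attack at C5=C6 or at both olefins), which would give a 6,8-diol able to lactonise either way. Fallback: the two ring-B olefins are never present together. From enone 12, rhodium-catalysed 1,4-hydrosilylation (Et3SiH, RhCl(PPh3)3) should deliver hydride to C5 from the α-face and give the triethylsilyl enol ether F1. Rubottom oxidation (m-CPBA, then mild acid) on the same face gives the 6α-hydroxy 7-ketone F2, and silylation gives the TIPS ether F3. Kinetic enolisation away from the oxygenated C6 and triflation give the C7=C8 enol triflate F4, and coupling with 14 gives the β,γ-unsaturated ester F5. Hydroboration–oxidation of this single olefin (boron at C8, α-face) gives the 8α-hydroxy ester F6, which lactonises under acid to 21, where the route is rejoined.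

3. Step 24. The hindered C6 TIPS ether may be cleaved so slowly that, meanwhile, the lactone opens or relocates to O6, the allylic ester is lost or the diene cyclises across the ring. Fallback: the hard desilylation is done before the ester is in place. Both silyl ethers of 31 are removed (TBAF/AcOH, prolonged) to give the 6α,15-diol F7. The primary allylic C15 hydroxyl is then acylated selectively with 36 (EDC, DMAP, 0 °C; the flanked secondary C6 hydroxyl reacts far more slowly) to give the mono-ester F8. Only the primary TBS ether then remains, and brief HF·pyridine/pyridine at 0 °C gives 38.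

Further compounds
F0 | step 17 | none | none
F1 | step 9 | 15-[(tert-butyldiphenylsilyl)oxy]-3,3-(ethylenedioxy)-7-[(triethylsilyl)oxy]-11,12,13-trinor-4βH,5αH-eudesm-6-ene | C[C@]12CCC3(OCCO3)[C@@H](CO[Si](c4ccccc4)(c5ccccc5)C(C)(C)C)[C@@H]1C=C(O[Si](CC)(CC)CC)CC2
F2 | step 9 | 15-[(tert-butyldiphenylsilyl)oxy]-3,3-(ethylenedioxy)-6α-hydroxy-11,12,13-trinor-4βH,5αH-eudesman-7-one | C[C@]12CCC3(OCCO3)[C@@H](CO[Si](c4ccccc4)(c5ccccc5)C(C)(C)C)[C@@H]1[C@@H](O)C(=O)CC2
F3 | step 9 | 15-[(tert-butyldiphenylsilyl)oxy]-3,3-(ethylenedioxy)-6α-[(triisopropylsilyl)oxy]-11,12,13-trinor-4βH,5αH-eudesman-7-one | C[C@]12CCC3(OCCO3)[C@@H](CO[Si](c4ccccc4)(c5ccccc5)C(C)(C)C)[C@@H]1[C@@H](O[Si](C(C)C)(C(C)C)C(C)C)C(=O)CC2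
F4 | step 9 | 15-[(tert-butyldiphenylsilyl)oxy]-3,3-(ethylenedioxy)-6α-[(triisopropylsilyl)oxy]-11,12,13-trinor-4βH,5αH-eudesm-7-en-7-yl trifluoromethanesulfonate | C[C@]12CCC3(OCCO3)[C@@H](CO[Si](c4ccccc4)(c5ccccc5)C(C)(C)C)[C@@H]1[C@@H](O[Si](C(C)C)(C(C)C)C(C)C)C(OS(=O)(=O)C(F)(F)F)=CC2
F5 | step 9 | ethyl 15-[(tert-butyldiphenylsilyl)oxy]-3,3-(ethylenedioxy)-6α-[(triisopropylsilyl)oxy]-13-nor-4βH,5αH-eudesm-7-en-12-oate | C[C@]12CCC3(OCCO3)[C@@H](CO[Si](c4ccccc4)(c5ccccc5)C(C)(C)C)[C@@H]1[C@@H](O[Si](C(C)C)(C(C)C)C(C)C)C(CC(=O)OCC)=CC2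
F6 | step 9 | ethyl 15-[(tert-butyldiphenylsilyl)oxy]-3,3-(ethylenedioxy)-8α-hydroxy-6α-[(triisopropylsilyl)oxy]-13-nor-4βH,5αH,7αH-eudesman-12-oate | C[C@]12CCC3(OCCO3)[C@@H](CO[Si](c4ccccc4)(c5ccccc5)C(C)(C)C)[C@@H]1[C@@H](O[Si](C(C)C)(C(C)C)C(C)C)[C@H](CC(=O)OCC)[C@@H](O)C2
F7 | step 24 | 6α,15-dihydroxy-7αH,8βH-germacra-1(10)E,4Z,11(13)-trien-12,8-olide | C=C1C(=O)O[C@H]2C/C(C)=C/CC/C(CO)=C/[C@@H](O)[C@H]12
F8 | step 24 | 15-({(2E)-4-[(tert-butyldimethylsilyl)oxy]-2-methylbut-2-enoyl}oxy)-6α-hydroxy-7αH,8βH-germacra-1(10)E,4Z,11(13)-trien-12,8-olide | C=C1C(=O)O[C@H]2C/C(C)=C/CC/C(COC(=O)/C(C)=C/CO[Si](C)(C)C(C)(C)C)=C/[C@@H](O)[C@H]12
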